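**Retrosynthetic overview** (ring A = benzoic acid ring, ring B = cresol-derived ring)
1. Target 14 ⇐ aldehyde 13 by a final chlorite oxidation; the formyl group serves first as the SNAr activator and last as the acid precursor, so no protecting group remains at the end.
2. Key C–C disconnection: ring B–CH2OAc ⇐ aryl bromide 8 + Bu3SnCH2OAc 12, an acetoxymethyl carbanion equivalent (α-oxygenated d1 reagent), joined under palladium catalysis with the acetate already in place.
3. Prenyl ⇐ allyl (cross-metathesis); C-allyl ⇐ O-allyl (Claisen); ring B OH ⇐ OMe (BBr3, which an allyl group survives but a prenyl group would not).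
4. Diaryl ether and allyl ether ⇐ two SNAr reactions in one flask on 2,6-difluorobenzaldehyde, first with 6-bromocreosol, then with allyl alcohol.
5. No ring is constructed: both benzene rings are bought (creosol and 2,6-difluorobenzaldehyde).

Assumption: the target has no stereocentre and no stereogenic double bond, so it is achiral and no enantiocontrol is needed.

**Route**

Step 1
Reactants: 1 creosol (2-methoxy-4-methylphenol)
Product: 2 2-bromo-6-methoxy-4-methylphenol
Conditions: Br2 (1.02 equiv), CH2Cl2, 0 °C, 1 h
Reagents that add atoms: bromine, BrBr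
Why: Electrophilic aromatic bromination; the free OH is the strongest director and its para position is blocked by the methyl group, so bromine enters the only free ortho position, as in the ring bromination of eugenol and vanillin.

Step 2
Reactants: 2 2-bromo-6-methoxy-4-methylphenol; 3 2,6-difluorobenzaldehyde
Product: 5 2-(2-bromo-6-methoxy-4-methylphenoxy)-6-(prop-2-en-1-yloxy)benzaldehyde, via fluoro diaryl ether 4 (not isolated)
Conditions: K2CO3 (1.5 equiv), DMF, 70 °C, 8 h; then NaOCH2CH=CH2 (2.5 equiv, pre-formed from allyl alcohol and NaH in THF), 0 °C → rt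
Reagents that add atoms: allyl alcohol (prop-2-en-1-ol), C=CCO
Why: Two sequential nucleophilic aromatic substitutions (SNAr) activated by the ortho-formyl group; the weaker phenoxide is used first on the more electrophilic difluoride and stops at mono-substitution, then the stronger allyloxide displaces the remaining fluoride, which is a far better SNAr leaving group than the aryloxide.

Step 3
Reactants: 5 2-(2-bromo-6-methoxy-4-methylphenoxy)-6-(prop-2-en-1-yloxy)benzaldehyde
Product: 6 6-(2-bromo-6-methoxy-4-methylphenoxy)-2-hydroxy-3-(prop-2-en-1-yl)benzaldehyde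
Conditions: N,N-diethylaniline, 195 °C, 4 h, argon
Reagents that add atoms: none
Why: Aromatic Claisen rearrangement ([3,3]-sigmatropic shift); only one ortho position of the allyl ether (C3) carries hydrogen, so the allyl group is delivered there and tautomerisation gives the hydrogen-bonded salicylaldehyde.

Step 4
Reactants: 6 6-(2-bromo-6-methoxy-4-methylphenoxy)-2-hydroxy-3-(prop-2-en-1-yl)benzaldehyde
Product: 7 6-(2-bromo-6-hydroxy-4-methylphenoxy)-2-hydroxy-3-(prop-2-en-1-yl)benzaldehyde
Conditions: BBr3 (3.5 equiv), CH2Cl2, −78 → 0 °C; aqueous NaHCO3 work-up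
Reagents that add atoms: none
Why: Lewis-acid cleavage of an aryl methyl ether (BBr3 demethylation, bromide attacks the O-methyl of the boron-complexed ether); the diaryl ether, aryl bromide and chelated aldehyde are inert, and a terminal allyl group tolerates cold BBr3 as in the demethylation of eugenol.

Step 5
Reactants: 7 6-(2-bromo-6-hydroxy-4-methylphenoxy)-2-hydroxy-3-(prop-2-en-1-yl)benzaldehyde
Product: 8 6-(2-bromo-6-hydroxy-4-methylphenoxy)-2-hydroxy-3-(3-methylbut-2-en-1-yl)benzaldehyde
Conditions: 2-methylbut-2-ene (about 50 equiv), second-generation Grubbs catalyst (H2IMes)(PCy3)Cl2Ru=CHPh (5 mol%), 1,4-benzoquinone (10 mol%), CH2Cl2, 40 °C, sealed tube, 12 h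
Reagents that add atoms: 2-methylbut-2-ene, CC=C(C)C
Why: Olefin cross-metathesis with excess 2-methylbut-2-ene turns the terminal allyl group into the prenyl group with loss of propene; free phenols, the aldehyde and the aryl bromide are tolerated, and benzoquinone suppresses allyl-to-propenyl isomerisation.

Step 6
Reactants: 9 tributyltin hydride (Bu3SnH)
Product: 12 (tributylstannyl)methyl acetate, via tributylstannyllithium 10 (not isolated), via lithium (tributylstannyl)methoxide 11 (not isolated)
Conditions: LiN(iPr)2 (1.05 equiv), THF, 0 °C; (CH2O)n (1.3 equiv), 0 °C → rt; then Ac2O (1.5 equiv), 0 °C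
Reagents that add atoms: paraformaldehyde (as formaldehyde), C=O; acetic anhydride, CC(=O)OC(C)=O
Why: Addition of a stannyl anion to formaldehyde (Still's hydroxymethylstannane synthesis) followed by O-acylation of the lithium alkoxide in the same flask gives a storable α-acyloxy stannane that acts as an acetoxymethyl carbanion equivalent.

Step 7
Reactants: 8 6-(2-bromo-6-hydroxy-4-methylphenoxy)-2-hydroxy-3-(3-methylbut-2-en-1-yl)benzaldehyde; 12 (tributylstannyl)methyl acetate
Product: 13 {2-[2-formyl-3-hydroxy-4-(3-methylbut-2-en-1-yl)phenoxy]-3-hydroxy-5-methylphenyl}methyl acetate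
Conditions: 12 (1.5 equiv), Pd(PPh3)4 (10 mol%), CuI (20 mol%), 1,4-dioxane, 95 °C, argon, 16 h
Reagents that add atoms: none
Why: Proposed new method: zerovalent palladium inserts into the aryl C–Br bond, the α-acyloxymethyl group (activated by the α-oxygen and by carbonyl coordination to tin, assisted by CuI) transfers from tin in preference to butyl, and reductive elimination forms ArCH2OAc under neutral conditions that spare the acetate, phenols, aldehyde and prenyl group, so a nucleophilic CH2OAc carbon is joined to an aryl halide carbon although both are electrophilic in normal reactivity; the closest known reaction type is the Kosugi–Migita–Stille hydroxymethylation and methoxymethylation of aryl bromides with Bu3SnCH2OH and Bu3SnCH2OMe.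

Step 8
Reactants: 13 {2-[2-formyl-3-hydroxy-4-(3-methylbut-2-en-1-yl)phenoxy]-3-hydroxy-5-methylphenyl}methyl acetate
Product: 14 7-O-acetylsecopenicillide C, 6-[2-(acetoxymethyl)-6-hydroxy-4-methylphenoxy]-2-hydroxy-3-(3-methylbut-2-en-1-yl)benzoic acid
Conditions: NaClO2 (3 equiv), NaH2PO4 (4 equiv), 2-methylbut-2-ene (40 equiv), t-BuOH/THF/H2O, 0 °C → rt, 2 h
Reagents that add atoms: sodium chlorite NaClO2, [Na+].[O-]Cl=O
Why: Pinnick (Lindgren–Kraus) oxidation; chlorous acid adds to the aldehyde and fragments to the carboxylic acid, the large excess of alkene scavenger traps HOCl before it can chlorinate the prenyl group or the phenol rings, and the buffered pH of about 4 leaves the acetate intact.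

**Compound list**
1 | creosol (2-methoxy-4-methylphenol) | COc1cc(C)ccc1O | starting material
2 | 2-bromo-6-methoxy-4-methylphenol | COc1cc(C)cc(Br)c1O | intermediate
3 | 2,6-difluorobenzaldehyde | O=Cc1c(F)cccc1F | starting material
4 | 2-(2-bromo-6-methoxy-4-methylphenoxy)-6-fluorobenzaldehyde | COc1cc(C)cc(Br)c1Oc1cccc(F)c1C=O | intermediate (not isolated)
5 | 2-(2-bromo-6-methoxy-4-methylphenoxy)-6-(prop-2-en-1-yloxy)benzaldehyde | COc1cc(C)cc(Br)c1Oc1cccc(OCC=C)c1C=O | intermediate
6 | 6-(2-bromo-6-methoxy-4-methylphenoxy)-2-hydroxy-3-(prop-2-en-1-yl)benzaldehyde | COc1cc(C)cc(Br)c1Oc1ccc(CC=C)c(O)c1C=O | intermediate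
7 | 6-(2-bromo-6-hydroxy-4-methylphenoxy)-2-hydroxy-3-(prop-2-en-1-yl)benzaldehyde | Cc1cc(O)c(Oc2ccc(CC=C)c(O)c2C=O)c(Br)c1 | intermediate
8 | 6-(2-bromo-6-hydroxy-4-methylphenoxy)-2-hydroxy-3-(3-methylbut-2-en-1-yl)benzaldehyde | Cc1cc(O)c(Oc2ccc(CC=C(C)C)c(O)c2C=O)c(Br)c1 | intermediate
9 | tributyltin hydride (Bu3SnH) | CCCC[SnH](CCCC)CCCC | starting material
10 | tributylstannyllithium (Bu3SnLi) | [Li][Sn](CCCC)(CCCC)CCCC | intermediate (not isolated)
11 | lithium (tributylstannyl)methoxide (Bu3SnCH2OLi) | [Li+].[O-]C[Sn](CCCC)(CCCC)CCCC | intermediate (not isolated)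
12 | (tributylstannyl)methyl acetate (Bu3SnCH2OAc) | CC(=O)OC[Sn](CCCC)(CCCC)CCCC | intermediate
13 | {2-[2-formyl-3-hydroxy-4-(3-methylbut-2-en-1-yl)phenoxy]-3-hydroxy-5-methylphenyl}methyl acetate | CC(=O)OCc1cc(C)cc(O)c1Oc1ccc(CC=C(C)C)c(O)c1C=O | intermediate
14 | 7-O-acetylsecopenicillide C | CC(=O)OCc1cc(C)cc(O)c1Oc1ccc(CC=C(C)C)c(O)c1C(=O)O | target

**Step count**
Total steps: 8. Longest linear sequence: 7 (steps 1, 2, 3, 4, 5, 7, 8 from creosol); step 6 is a one-step side branch.

**Three steps most likely to fail, with fallbacks**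

Step 7 is the riskiest. Transfer of an sp3 group from tin to an electron-rich, ortho-aryloxy aryl palladium bromide is slow. Butyl transfer, protodebromination or ionisation of the benzylic acetate product by palladium could compete. The fallback sets out from 8 and uses a different organometallic under Suzuki–Miyaura conditions: potassium (acetoxymethyl)trifluoroborate, Pd(dba)2, RuPhos, Na2CO3, dioxane/H2O, 90 °C. The acetate is lost in the basic aqueous medium, which gives the benzylic alcohol 2-hydroxy-6-[2-hydroxy-6-(hydroxymethyl)-4-methylphenoxy]-3-(3-methylbut-2-en-1-yl)benzaldehyde F1. The primary alcohol is then acetylated in the presence of the two phenols with vinyl acetate and immobilised Candida antarctica lipase B (MTBE, 35 °C). This comes back to the route at 13.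

Step 8 is next. Two free, electron-rich phenol rings and the prenyl alkene can be chlorinated by HOCl if scavenging is incomplete. The fallback sets out from 13 and masks the phenols first: Ac2O, pyridine and catalytic DMAP give the triacetate aldehyde {3-acetoxy-2-[3-acetoxy-2-formyl-4-(3-methylbut-2-en-1-yl)phenoxy]-5-methylphenyl}methyl acetate F2. The same chlorite oxidation then gives the triacetate acid 2-acetoxy-6-[2-acetoxy-6-(acetoxymethyl)-4-methylphenoxy]-3-(3-methylbut-2-en-1-yl)benzoic acid F3. Pyrrolidine (CH2Cl2, 0 °C) aminolyses the two aryl acetates far faster than the alkyl acetate. This comes back to the route at 14.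

Step 4 is third. HBr formed in situ can add to the allyl group or close a dihydrobenzofuran with the neighbouring phenol. The fallback sets out from 4, isolated by stopping step 2 after its first stage, and moves the demethylation ahead of any alkene:
- BBr3 (CH2Cl2, −78 → 0 °C) gives 2-(2-bromo-6-hydroxy-4-methylphenoxy)-6-fluorobenzaldehyde F4.
- MOMCl and i-Pr2NEt give the methoxymethyl ether 2-[2-bromo-6-(methoxymethoxy)-4-methylphenoxy]-6-fluorobenzaldehyde F5.
- SNAr with sodium 2-methylbut-3-en-2-olate (NaH, THF/DMF, 0 °C → rt) gives the tertiary allyl ether 2-[2-bromo-6-(methoxymethoxy)-4-methylphenoxy]-6-[(2-methylbut-3-en-2-yl)oxy]benzaldehyde F6.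
- Claisen rearrangement in toluene at 110 °C places the prenyl group directly, giving 6-[2-bromo-6-(methoxymethoxy)-4-methylphenoxy]-2-hydroxy-3-(3-methylbut-2-en-1-yl)benzaldehyde F7.
- Mild acetal hydrolysis (2 M HCl, THF/i-PrOH, 40 °C) comes back to the route at 8, bypassing steps 3 to 5.

**Further compounds**
F1 | step 7 | 2-hydroxy-6-[2-hydroxy-6-(hydroxymethyl)-4-methylphenoxy]-3-(3-methylbut-2-en-1-yl)benzaldehyde | OCc1cc(C)cc(O)c1Oc1ccc(CC=C(C)C)c(O)c1C=O
F2 | step 8 | {3-acetoxy-2-[3-acetoxy-2-formyl-4-(3-methylbut-2-en-1-yl)phenoxy]-5-methylphenyl}methyl acetate | CC(=O)OCc1cc(C)cc(OC(C)=O)c1Oc1ccc(CC=C(C)C)c(OC(C)=O)c1C=O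
F3 | step 8 | 2-acetoxy-6-[2-acetoxy-6-(acetoxymethyl)-4-methylphenoxy]-3-(3-methylbut-2-en-1-yl)benzoic acid | CC(=O)OCc1cc(C)cc(OC(C)=O)c1Oc1ccc(CC=C(C)C)c(OC(C)=O)c1C(=O)O
F4 | step 4 | 2-(2-bromo-6-hydroxy-4-methylphenoxy)-6-fluorobenzaldehyde | Cc1cc(O)c(Oc2cccc(F)c2C=O)c(Br)c1
F5 | step 4 | 2-[2-bromo-6-(methoxymethoxy)-4-methylphenoxy]-6-fluorobenzaldehyde | COCOc1cc(C)cc(Br)c1Oc1cccc(F)c1C=O
F6 | step 4 | 2-[2-bromo-6-(methoxymethoxy)-4-methylphenoxy]-6-[(2-methylbut-3-en-2-yl)oxy]benzaldehyde | COCOc1cc(C)cc(Br)c1Oc1cccc(OC(C)(C)C=C)c1C=O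
F7 | step 4 | 6-[2-bromo-6-(methoxymethoxy)-4-methylphenoxy]-2-hydroxy-3-(3-methylbut-2-en-1-yl)benzaldehyde | COCOc1cc(C)cc(Br)c1Oc1ccc(CC=C(C)C)c(O)c1C=O
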